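## The problem

The target 24 is an 18-membered macrocycle made of four benzene rings. Ring A carries the carbinol carbon Cα at A1, hydroxyls at A3 and A4 and an ether oxygen at A5 leading to B1 of the para-phenylene ring B; B4 is tied by a CH2–CH2 bridge to C1 of ring C, whose C2 bears the second ether oxygen (to D1 of the meta-phenylene ring D) and whose C3 bears a hydroxyl; D3 carries Cβ, the methylene bonded to Cα. A synthesis therefore has to make two diaryl ethers, one of them (C2–O–D1) flanked on both sides, two two-carbon bridges and the large ring. Cα (S) is the only stereocentre, so nothing in the molecule can relay chirality to it and it must be set by a reagent or catalyst. The Cα–OH group is benzylic and para to the free A4 hydroxyl, so the finished molecule can ionise to a quinone methide under acid or strong base (racemisation, elimination towards a stilbene), and the C–O bond is at risk under forcing hydrogenolysis; the ring A catechol is also easily oxidised. The phenols should therefore be released late and the last steps kept near neutral. The feature that opens the molecule is that Cα bears ring A and is bonded to a methylene on D3: a 1,2-diarylethanol with oxygen on the ring A side, which maps onto an aryl nucleophile (A1), a vinylboron two-carbon unit (Cα, Cβ) and an aryl electrophile (D3), the C–B bond being exchanged for C–O with retention afterwards. A second useful feature is that the bridge carbons on ring B and ring C sit para and ortho to the ether oxygens, so a formyl group can first activate ether formation by fluoride displacement and then become the bridge carbon.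

## Retrosynthesis

**Releasing the sensitive groups last (24 from 23 from 22).** The last bond cut is O–Si at Cα, and before it the three O–benzyl bonds and the alkene of the B4–C1 bridge. Keeping Cα–O as a silyl ether through the hydrogenation protects the benzylic C–O bond, and a buffered fluoride step as the final operation avoids both acid and phenoxide. One hydrogenation over palladium on carbon saturates the bridge of 22 and frees the three phenols to give 23, so no separate deprotection of the ring oxygens is needed.

**Ring closure at the B4–C1 bridge (22 from 21).** The macrocycle is opened at the CH=CH between B4 and C1, which leads to the acyclic dialdehyde 21. This cut is preferred to closure at an ether (the C2 oxygen is hindered and ring D is not activated) and to closure at Cα–Cβ (which would load the stereocentre onto the ring-forming step). It joins two identical functional groups that need no differentiation and lies far from Cα. The forward reaction must tolerate one silyl and three benzyl ethers and must be run under high dilution; the alkene geometry does not matter.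

**Adjusting the coupling product (21 from 20 from 19 from 18).** The two aldehydes of 21 come from the dioxolanes of 20, the silyl ether from carbinol 19, and the carbinol from the secondary pinacol boronate 18 by stereoretentive oxidation. These changes only convert the groups needed for the coupling into those needed for ring closure.

**The conjunctive cut (18 from 8, 15 and 14).** Cutting A1–Cα and Cβ–D3 divides 18 into the ring A–O–ring B bromide 8, the vinylboronic ester 15 and the ring C–O–ring D triflate 14. Compared with adding a ring A metal species to an enolisable arylacetaldehyde, or with asymmetric reduction of a diaryl ketone built in extra steps, this cut joins two halves of similar size and sets Cα in the same catalytic step. The forward reaction needs clean bromine–lithium exchange on 8, functional groups limited to ethers and acetals (which both halves satisfy), and a chiral ligand on palladium to choose the alkene face.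

**Fragment 1 (8 from 7 from 5 and 6; 5 from 3 from 2 from 1).** The dioxolane of 8 masks the aldehyde of 7, whose diaryl ether is cut at O–B1 into phenol 5 and 4-fluorobenzaldehyde 6, the formyl group activating the fluoride. Phenol 5 has three adjacent ring A oxygens, two benzylated and one free. Desymmetrising a pyrogallol would not deliver this pattern reliably, so the free oxygen is traced to the formyl group of 3 (aryl migration to oxygen). 3 is traced to catechol aldehyde 2 and this to the commercial bromo-ortho-vanillin 1, in which the bromine already sits para to the central oxygen.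

**Fragment 2 (14 from 13 from 12 from 10 and 11; 10 from 9).** The triflate of 14 comes from phenol 13, the dioxolane from aldehyde 12, and the hindered ether is cut at C2–O into fluoroaldehyde 10 and resorcinol 11. The cut is made on the ring C side because only there does an ortho formyl group activate displacement. 10 is the benzyl ether of commercial 9. The forward reaction needs mono-arylation of 11, which an excess of 11 should secure.

## Roads not taken

Alternative 1: Ring contraction of a macrocyclic dibenzyl ether. Here Cα–Cβ is cut and traced to a 19-membered ring in which an oxygen sits between Cα and the ring D methylene, the α-stannyl ether A1. In the forward direction n-BuLi exchanges tin for lithium at Cα, the ring D benzyl group shifts from oxygen to carbon ([1,2]-Wittig), and the 18-membered tris-silyl ether A2 results with its carbinol already free.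
- Merits: the ring is closed at an easy ether-forming stage; the carbinol needs no protecting group; the phenol silyl ethers of A2 fall in one fluoride step, with no titanium chemistry and no hydrogenation next to a benzylic C–O bond. In these respects the route is better than the chosen one.
- Weak points: the lithiated carbon is a benzylic α-alkoxy carbanion, which is configurationally labile, and the shift passes through a radical pair, so transfer of configuration from A1 to A2 is uncertain. Enantioenriched A1 needs an asymmetric step of its own, stoichiometric tin, and an alkyllithium in the presence of three aryl silyl ethers.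
- Comparison: the chosen plan sets against these advantages a stereocentre that is created under catalyst control as a configurationally stable C–B bond, in the step that also joins the two halves.

Alternative 2: Two-carbon stitching of ring B and ring C iodides. Both aryl–vinyl bonds of the B4–C1 bridge are cut, giving the seco bis-iodide A3 and (E)-1,2-bis(tributylstannyl)ethene A4. A double Stille coupling with Pd2(dba)3/AsPh3 would close the ring as the macrocyclic (E)-stilbene A5, the geometric isomer of 22.
- Merits: two C–C bonds and the ring form in one neutral operation; no aldehydes are involved, so no acetals have to be put on and taken off; the Cα silyl ether never meets low-valent titanium. In ring-closing step economy this is as good as or better than the McMurry closure.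
- Weak points: the key step does nothing for Cα, which must be made separately in A3; the iodides of A3 rule out an aryllithium-based union of the halves; the ring C iodide is flanked by the aryloxy group; the first coupling is intermolecular, so oligomers compete; the reagent A4 imposes the E geometry whether or not the ring accommodates it; tin and arsenic are used in quantity.
- Comparison: the chosen plan answers with formyl groups that serve twice (ether formation, then ring closure), a ring closure free to adopt either alkene geometry, and fragment union plus stereocentre in a single step.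

Alternative 3: Oxidative phenol coupling for the ring A ether. The A5–O bond is cut. In the seco bis-phenol A6, ring A is a 3,5-dibromo-4-hydroxyphenyl group and ring B a 3,5-dichloro-4-hydroxyphenyl group. Tl(NO3)3 in methanol oxidises the ring A phenol, the ring B oxygen attacks the bromine-bearing A5, and zinc/acetic acid work-up expels bromide to give the macrocyclic ether A7.
- Merits: the ring closes by forming an ether without an activating group, at low temperature, with both bridges already saturated, so the late alkene hydrogenation disappears.
- Weak points: the halogens are control elements that must be dealt with afterwards (the A3 bromide of A7 has to become a hydroxyl, the two chlorides have to be removed); the oxidant is toxic and stoichiometric; the oxidised ring A phenol is para to the Cα silyl ether, so quinone methide formation threatens the stereocentre; A6 must be assembled linearly with the C–D ether, the saturated bridge and Cα all in place.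
- Comparison: the ring closure itself is arguably gentler than a titanium-mediated coupling. The chosen plan sets against it a shorter, convergent sequence with no atoms introduced only to be removed.

Key step: step 10

## Route

Remark on the chemistry: the enantiomer of the ferrocenyl diphosphine used in step 10 is taken to be the one whose known facial preference with simple aryl partners leads to (S)-18, a choice that can be verified on alcohol 19; the alkene of 22 forms without control of geometry and is drawn as Z, either isomer serving equally.

Step 1
Reactants: 1 5-bromo-2-hydroxy-3-methoxybenzaldehyde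
Product: 2 5-bromo-2,3-dihydroxybenzaldehyde
Conditions: BBr3, CH2Cl2, −78 °C to rt; aqueous work-up
Reagents that add atoms: none
Why: Lewis acid cleavage of an aryl methyl ether; the aldehyde and the aryl bromide are inert to BBr3 at this temperature.

Step 2
Reactants: 2 5-bromo-2,3-dihydroxybenzaldehyde
Product: 3 2,3-bis(benzyloxy)-5-bromobenzaldehyde
Conditions: BnBr (2.5 equiv), K2CO3, DMF, 60 °C
Reagents that add atoms: benzyl bromide, BrCc1ccccc1
Why: Williamson etherification of both phenols; gentle heating brings the hydrogen-bonded 2-hydroxyl to completion.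

Step 3
Reactants: 3 2,3-bis(benzyloxy)-5-bromobenzaldehyde
Product: 5 2,3-bis(benzyloxy)-5-bromophenol, via aryl formate 4 (not isolated)
Conditions: mCPBA, CH2Cl2, rt; then K2CO3, MeOH, rt
Reagents that add atoms: 3-chloroperoxybenzoic acid, OOC(=O)c1cccc(Cl)c1
Why: Baeyer–Villiger oxidation of an ortho-alkoxybenzaldehyde, in which the electron-rich aryl group migrates to oxygen, followed by methanolysis of the formate; this gives the three ring A oxygens already differentiated.

Step 4
Reactants: 5 2,3-bis(benzyloxy)-5-bromophenol; 6 4-fluorobenzaldehyde
Product: 7 4-[2,3-bis(benzyloxy)-5-bromophenoxy]benzaldehyde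
Conditions: K2CO3, DMF, 120 °C
Reagents that add atoms: none
Why: Nucleophilic aromatic substitution of a para-formyl-activated fluoride by the phenoxide; the unactivated aryl bromide does not react.

Step 5
Reactants: 7 4-[2,3-bis(benzyloxy)-5-bromophenoxy]benzaldehyde
Product: 8 2-{4-[2,3-bis(benzyloxy)-5-bromophenoxy]phenyl}-1,3-dioxolane (fragment 1)
Conditions: ethylene glycol, p-TsOH (cat.), toluene, reflux, Dean–Stark
Reagents that add atoms: ethylene glycol, OCCO
Why: Acid-catalysed acetalisation with removal of water; it masks the aldehyde against the aryllithium of step 10.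

Step 6
Reactants: 9 2-fluoro-3-hydroxybenzaldehyde
Product: 10 3-(benzyloxy)-2-fluorobenzaldehyde
Conditions: BnBr, K2CO3, DMF, rt
Reagents that add atoms: benzyl bromide, BrCc1ccccc1
Why: Williamson etherification of the phenol; the C–F bond is not attacked by carbonate at room temperature.

Step 7
Reactants: 10 3-(benzyloxy)-2-fluorobenzaldehyde; 11 resorcinol
Product: 12 3-(benzyloxy)-2-(3-hydroxyphenoxy)benzaldehyde
Conditions: 11 (4 equiv), K2CO3, DMSO, 100 °C
Reagents that add atoms: none
Why: Nucleophilic aromatic substitution of the fluoride ortho to the formyl group, which builds the doubly flanked C2–O–D1 ether; the excess of 11 favours mono-arylation.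

Step 8
Reactants: 12 3-(benzyloxy)-2-(3-hydroxyphenoxy)benzaldehyde
Product: 13 3-[2-(benzyloxy)-6-(1,3-dioxolan-2-yl)phenoxy]phenol
Conditions: ethylene glycol, p-TsOH (cat.), toluene, reflux, Dean–Stark
Reagents that add atoms: ethylene glycol, OCCO
Why: Acid-catalysed acetalisation; the free phenol does not interfere.

Step 9
Reactants: 13 3-[2-(benzyloxy)-6-(1,3-dioxolan-2-yl)phenoxy]phenol
Product: 14 3-[2-(benzyloxy)-6-(1,3-dioxolan-2-yl)phenoxy]phenyl trifluoromethanesulfonate (fragment 2)
Conditions: PhNTf2, Et3N, DMAP (cat.), CH2Cl2, rt
Reagents that add atoms: N-phenylbis(trifluoromethanesulfonimide), O=S(=O)(N(c1ccccc1)S(=O)(=O)C(F)(F)F)C(F)(F)F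
Why: Sulfonylation of the phenol with a non-acidic triflating agent, so the dioxolane is not endangered.

Step 10
Reactants: 8 2-{4-[2,3-bis(benzyloxy)-5-bromophenoxy]phenyl}-1,3-dioxolane; 15 4,4,5,5-tetramethyl-2-vinyl-1,3,2-dioxaborolane; 14 3-[2-(benzyloxy)-6-(1,3-dioxolan-2-yl)phenoxy]phenyl trifluoromethanesulfonate
Product: 18 (S)-2-[1-{3,4-bis(benzyloxy)-5-[4-(1,3-dioxolan-2-yl)phenoxy]phenyl}-2-{3-[2-(benzyloxy)-6-(1,3-dioxolan-2-yl)phenoxy]phenyl}ethyl]-4,4,5,5-tetramethyl-1,3,2-dioxaborolane, via aryllithium 16 (not isolated), via vinylboron ate complex 17 (not isolated)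
Conditions: 8, t-BuLi (2.0 equiv), THF, −78 °C; 15, −78 °C to rt; then 14, Pd(OAc)2 (3 mol%), 1,1'-bis[bis(4-methoxy-3,5-dimethylphenyl)phosphino]-2,2'-bis[α-(dimethylamino)benzyl]ferrocene (MandyPhos type, single enantiomer, 3.6 mol%), KOTf (2 equiv), THF, 60 °C
Reagents that add atoms: none
Why: Bromine–lithium exchange on 8 gives aryllithium 16, which adds to boron of 15 to form the four-coordinate vinylboron ate complex 17. Zerovalent palladium, generated from Pd(OAc)2 and the diphosphine, inserts into the C–O bond of triflate 14; the cationic arylpalladium species binds the vinyl group of 17 and triggers an anti 1,2-shift of the ring A aryl group from boron to Cα while Cβ bonds to palladium, and reductive elimination then forms Cβ–D3. This is the known enantioselective conjunctive cross-coupling of aryllithium-derived vinylboron ate complexes with aryl triflates, applied here to larger partners. No ring is closed. The new stereocentre at Cα is controlled by the enantiomer of the ferrocenyl diphosphine on palladium, which decides the alkene face that is activated, and the enantiomer is chosen to give (S)-18. The regiochemistry (boron, later oxygen, next to ring A) is fixed because ring A is the group that migrates from boron. The step needs the conjunctive pathway to outrun direct aryl transfer and β-hydride elimination: ring A is electron-rich and unsubstituted ortho to boron, so it migrates readily, the wide-bite-angle diphosphine favours reductive elimination, and KOTf takes bromide out of solution, which would otherwise block the site needed for alkene binding.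

Step 11
Reactants: 18 (S)-pinacol boronate from step 10
Product: 19 (S)-1-{3,4-bis(benzyloxy)-5-[4-(1,3-dioxolan-2-yl)phenoxy]phenyl}-2-{3-[2-(benzyloxy)-6-(1,3-dioxolan-2-yl)phenoxy]phenyl}ethan-1-ol
Conditions: H2O2 (30%), NaOH (3 M aq.), THF, 0 °C to rt
Reagents that add atoms: hydrogen peroxide, OO
Why: Oxidation of the secondary boronate by 1,2-migration of carbon from boron to oxygen, which proceeds with retention, so (S)-C–B becomes (S)-C–OH; ethers and acetals are stable to basic peroxide.

Step 12
Reactants: 19 (S)-carbinol from step 11
Product: 20 (S)-tert-butyl(1-{3,4-bis(benzyloxy)-5-[4-(1,3-dioxolan-2-yl)phenoxy]phenyl}-2-{3-[2-(benzyloxy)-6-(1,3-dioxolan-2-yl)phenoxy]phenyl}ethoxy)dimethylsilane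
Conditions: TBSCl, imidazole, DMF, rt
Reagents that add atoms: tert-butyldimethylsilyl chloride, CC(C)(C)[Si](C)(C)Cl
Why: Silylation of a secondary alcohol; the silyl ether keeps the alcohol away from titanium in step 14 and shields the benzylic C–O bond in step 15.

Step 13
Reactants: 20 (S)-silyl ether bis-dioxolane from step 12
Product: 21 3-(benzyloxy)-2-{3-[(S)-2-{3,4-bis(benzyloxy)-5-(4-formylphenoxy)phenyl}-2-(tert-butyldimethylsilyloxy)ethyl]phenoxy}benzaldehyde
Conditions: PPTS, acetone/H2O, 50 °C
Reagents that add atoms: water, O
Why: Mild acid-catalysed hydrolysis of two aryl dioxolanes; a pyridinium acid is weak enough to leave the secondary silyl ether and the benzylic C–O bond intact.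

Step 14
Reactants: 21 (S)-dialdehyde from step 13
Product: 22 macrocyclic stilbene: 18-membered ring with a Z-CH=CH bridge between B4 and C1, benzyl ethers on the A3, A4 and C3 oxygens and a tert-butyldimethylsilyl ether at (S)-Cα
Conditions: TiCl4, Zn, pyridine, THF, reflux; slow addition of 21 (high dilution)
Reagents that add atoms: none
Why: Intramolecular McMurry coupling of two aryl aldehydes on low-valent titanium (pinacolate formation, then deoxygenation) closes the 18-membered ring; high dilution favours cyclisation, pyridine buffers Lewis acidity, and Cα is remote from the reacting centres.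

Step 15
Reactants: 22 macrocyclic stilbene from step 14
Product: 23 Cα-O-tert-butyldimethylsilyl ether of the target: saturated CH2–CH2 bridge, free hydroxyls at A3, A4 and C3, (S)-Cα
Conditions: H2 (1 atm), 10% Pd/C, EtOAc, rt
Reagents that add atoms: none
Why: Heterogeneous hydrogenation saturates the stilbene and hydrogenolyses the three aryl benzyl ethers in one operation; in an aprotic solvent the silyl ether is retained and protects the benzylic C–O bond at Cα.

Step 16
Reactants: 23 silyl ether of the target from step 15
Product: 24 target: (S)-configured 18-membered macrocycle with hydroxyls at A3, A4, C3 and Cα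
Conditions: TBAF, AcOH (1:1), THF, 0 °C to rt, argon
Reagents that add atoms: none
Why: Fluoride cleaves the Si–O bond without touching the C–O bond, so the configuration is kept; the acetic acid buffer keeps the phenols protonated, suppressing phenoxide-driven quinone methide formation and catechol oxidation.

## Compound list

1 | 5-bromo-2-hydroxy-3-methoxybenzaldehyde | O=Cc1cc(Br)cc(OC)c1O | starting material
2 | 5-bromo-2,3-dihydroxybenzaldehyde | O=Cc1cc(Br)cc(O)c1O | intermediate
3 | 2,3-bis(benzyloxy)-5-bromobenzaldehyde | O=Cc1cc(Br)cc(OCc2ccccc2)c1OCc1ccccc1 | intermediate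
4 | 2,3-bis(benzyloxy)-5-bromophenyl formate | O=COc1cc(Br)cc(OCc2ccccc2)c1OCc1ccccc1 | intermediate
5 | 2,3-bis(benzyloxy)-5-bromophenol | Oc1cc(Br)cc(OCc2ccccc2)c1OCc1ccccc1 | intermediate
6 | 4-fluorobenzaldehyde | O=Cc1ccc(F)cc1 | starting material
7 | 4-[2,3-bis(benzyloxy)-5-bromophenoxy]benzaldehyde | O=Cc1ccc(cc1)Oc1cc(Br)cc(OCc2ccccc2)c1OCc1ccccc1 | intermediate
8 | 2-{4-[2,3-bis(benzyloxy)-5-bromophenoxy]phenyl}-1,3-dioxolane (fragment 1) | Brc1cc(OCc2ccccc2)c(OCc2ccccc2)c(c1)Oc1ccc(cc1)C1OCCO1 | intermediate
9 | 2-fluoro-3-hydroxybenzaldehyde | O=Cc1cccc(O)c1F | starting material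
10 | 3-(benzyloxy)-2-fluorobenzaldehyde | O=Cc1cccc(OCc2ccccc2)c1F | intermediate
11 | resorcinol (benzene-1,3-diol) | Oc1cccc(O)c1 | starting material
12 | 3-(benzyloxy)-2-(3-hydroxyphenoxy)benzaldehyde | O=Cc1cccc(OCc2ccccc2)c1Oc1cccc(O)c1 | intermediate
13 | 3-[2-(benzyloxy)-6-(1,3-dioxolan-2-yl)phenoxy]phenol | Oc1cccc(c1)Oc1c(cccc1OCc1ccccc1)C1OCCO1 | intermediate
14 | 3-[2-(benzyloxy)-6-(1,3-dioxolan-2-yl)phenoxy]phenyl trifluoromethanesulfonate (fragment 2) | O=S(=O)(Oc1cccc(c1)Oc1c(cccc1OCc1ccccc1)C1OCCO1)C(F)(F)F | intermediate
15 | 4,4,5,5-tetramethyl-2-vinyl-1,3,2-dioxaborolane (vinylboronic acid pinacol ester) | C=CB1OC(C)(C)C(C)(C)O1 | starting material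
16 | {3,4-bis(benzyloxy)-5-[4-(1,3-dioxolan-2-yl)phenoxy]phenyl}lithium | [Li]c1cc(OCc2ccccc2)c(OCc2ccccc2)c(c1)Oc1ccc(cc1)C1OCCO1 | intermediate
17 | lithium {3,4-bis(benzyloxy)-5-[4-(1,3-dioxolan-2-yl)phenoxy]phenyl}(pinacolato)vinylborate | [Li+].C=C[B-]1(OC(C)(C)C(C)(C)O1)c1cc(OCc2ccccc2)c(OCc2ccccc2)c(c1)Oc1ccc(cc1)C1OCCO1 | intermediate
18 | (S)-2-[1-{3,4-bis(benzyloxy)-5-[4-(1,3-dioxolan-2-yl)phenoxy]phenyl}-2-{3-[2-(benzyloxy)-6-(1,3-dioxolan-2-yl)phenoxy]phenyl}ethyl]-4,4,5,5-tetramethyl-1,3,2-dioxaborolane | CC1(C)OB(OC1(C)C)[C@@H](Cc1cccc(c1)Oc1c(cccc1OCc1ccccc1)C1OCCO1)c1cc(OCc2ccccc2)c(OCc2ccccc2)c(c1)Oc1ccc(cc1)C1OCCO1 | intermediate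
19 | (S)-1-{3,4-bis(benzyloxy)-5-[4-(1,3-dioxolan-2-yl)phenoxy]phenyl}-2-{3-[2-(benzyloxy)-6-(1,3-dioxolan-2-yl)phenoxy]phenyl}ethan-1-ol | O[C@@H](Cc1cccc(c1)Oc1c(cccc1OCc1ccccc1)C1OCCO1)c1cc(OCc2ccccc2)c(OCc2ccccc2)c(c1)Oc1ccc(cc1)C1OCCO1 | intermediate
20 | (S)-tert-butyl(1-{3,4-bis(benzyloxy)-5-[4-(1,3-dioxolan-2-yl)phenoxy]phenyl}-2-{3-[2-(benzyloxy)-6-(1,3-dioxolan-2-yl)phenoxy]phenyl}ethoxy)dimethylsilane | CC(C)(C)[Si](C)(C)O[C@@H](Cc1cccc(c1)Oc1c(cccc1OCc1ccccc1)C1OCCO1)c1cc(OCc2ccccc2)c(OCc2ccccc2)c(c1)Oc1ccc(cc1)C1OCCO1 | intermediate
21 | 3-(benzyloxy)-2-{3-[(S)-2-{3,4-bis(benzyloxy)-5-(4-formylphenoxy)phenyl}-2-(tert-butyldimethylsilyloxy)ethyl]phenoxy}benzaldehyde | CC(C)(C)[Si](C)(C)O[C@@H](Cc1cccc(c1)Oc1c(C=O)cccc1OCc1ccccc1)c1cc(OCc2ccccc2)c(OCc2ccccc2)c(c1)Oc1ccc(C=O)cc1 | intermediate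
22 | macrocyclic Z-stilbene, tribenzyl ether (A3, A4, C3) and (S)-Cα tert-butyldimethylsilyl ether | c3ccccc3COc1cc2cc(c1OCc3ccccc3)Oc1ccc(cc1)/C=C\c1cccc(OCc3ccccc3)c1Oc1cccc(c1)C[C@@H]2O[Si](C)(C)C(C)(C)C | intermediate
23 | (S)-Cα-O-tert-butyldimethylsilyl ether of the target | Oc1cc2cc(c1O)Oc1ccc(cc1)CCc1cccc(O)c1Oc1cccc(c1)C[C@@H]2O[Si](C)(C)C(C)(C)C | intermediate
24 | target, (S)-configured macrocyclic tetraol | Oc1cc2cc(c1O)Oc1ccc(cc1)CCc1cccc(O)c1Oc1cccc(c1)C[C@@H]2O | target

## Step count and risks

Total: 16 steps. Longest linear sequence: 12 steps (steps 1 to 5, then 10 to 16); the second branch (steps 6 to 9) joins at step 10.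

**Step 10 (key step).** The most likely failures are inhibition of the cationic arylpalladium intermediate by bromide left from the exchange, incomplete exchange or ate formation leading to direct aryl transfer, and weaker face discrimination with partners this large. Fallback: form the same ate complex from the other side, free of halide. Bromide 8 is converted by Miyaura borylation (B2pin2, PdCl2(dppf), KOAc, dioxane, 80 °C) into 2-{3,4-bis(benzyloxy)-5-[4-(1,3-dioxolan-2-yl)phenoxy]phenyl}-4,4,5,5-tetramethyl-1,3,2-dioxaborolane F1, which is purified. Addition of vinyllithium F2 (made halide-free from tetravinylstannane and n-BuLi) gives ate complex 17 without lithium bromide, and coupling with 14 under the same palladium catalyst returns to the route at 18.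

**Step 14.** Oligomerisation may compete with ring closure, the coupling may stop at the pinacol, and low-valent titanium may cleave the benzylic C–O bond. Fallback: dialdehyde 21 is methylenated twice (Ph3P=CH2, THF) to the bis-styrene F3, (S)-tert-butyl(1-{3,4-bis(benzyloxy)-5-(4-vinylphenoxy)phenyl}-2-{3-[2-(benzyloxy)-6-vinylphenoxy]phenyl}ethoxy)dimethylsilane. Ring-closing metathesis with the second-generation Grubbs catalyst RuCl2(=CHPh)(H2IMes)(PCy3) in dilute solution then closes the ring with loss of ethene and returns to the route at 22 (either alkene geometry).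

**Step 7.** Double arylation of resorcinol, base-mediated condensation of its ring carbons with the aldehyde, and slow displacement at the doubly flanked fluoride are the concerns. Fallback: 10 is treated with 3-(allyloxy)phenol (K2CO3, DMSO) to give 2-[3-(allyloxy)phenoxy]-3-(benzyloxy)benzaldehyde F4, which cannot arylate twice. Deallylation with Pd(PPh3)4, K2CO3, MeOH returns to the route at 12.

**Step 13.** Partial loss of the silyl ether, or ionisation at Cα, may accompany hydrolysis of the two acetals. Fallback: the order is reversed. Carbinol 19 is hydrolysed first (dilute HCl, THF) to (S)-3-(benzyloxy)-2-{3-[2-{3,4-bis(benzyloxy)-5-(4-formylphenoxy)phenyl}-2-hydroxyethyl]phenoxy}benzaldehyde F5, which is then silylated (TBSCl, imidazole, DMF) to return to the route at 21.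

**Step 16.** Once the A4 phenol is free, fluoride or adventitious base may trigger loss of the Cα oxygen through a quinone methide, with racemisation, and the catechol may oxidise. Fallback: the silyl group is removed before the phenols are freed. Stilbene 22 is desilylated with TBAF in THF to the macrocyclic Z-stilbene carbinol tribenzyl ether F6, and hydrogenation over Pd/C in EtOAc then saturates the bridge and removes the benzyl groups, arriving directly at 24. This accepts a free benzylic alcohol during hydrogenolysis in exchange for a neutral final step.

## Further compounds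

F1 | step 10 | 2-{3,4-bis(benzyloxy)-5-[4-(1,3-dioxolan-2-yl)phenoxy]phenyl}-4,4,5,5-tetramethyl-1,3,2-dioxaborolane | CC1(C)OB(OC1(C)C)c1cc(OCc2ccccc2)c(OCc2ccccc2)c(c1)Oc1ccc(cc1)C1OCCO1
F2 | step 10 | vinyllithium | [Li]C=C
F3 | step 14 | (S)-tert-butyl(1-{3,4-bis(benzyloxy)-5-(4-vinylphenoxy)phenyl}-2-{3-[2-(benzyloxy)-6-vinylphenoxy]phenyl}ethoxy)dimethylsilane | CC(C)(C)[Si](C)(C)O[C@@H](Cc1cccc(c1)Oc1c(C=C)cccc1OCc1ccccc1)c1cc(OCc2ccccc2)c(OCc2ccccc2)c(c1)Oc1ccc(C=C)cc1
F4 | step 7 | 2-[3-(allyloxy)phenoxy]-3-(benzyloxy)benzaldehyde | O=Cc1cccc(OCc2ccccc2)c1Oc1cccc(OCC=C)c1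
F5 | step 13 | (S)-3-(benzyloxy)-2-{3-[2-{3,4-bis(benzyloxy)-5-(4-formylphenoxy)phenyl}-2-hydroxyethyl]phenoxy}benzaldehyde | O[C@@H](Cc1cccc(c1)Oc1c(C=O)cccc1OCc1ccccc1)c1cc(OCc2ccccc2)c(OCc2ccccc2)c(c1)Oc1ccc(C=O)cc1
F6 | step 16 | macrocyclic Z-stilbene tribenzyl ether with free (S)-Cα carbinol | c3ccccc3COc1cc2cc(c1OCc3ccccc3)Oc1ccc(cc1)/C=C\c1cccc(OCc3ccccc3)c1Oc1cccc(c1)C[C@@H]2O
A1 | alternative 1 | 19-membered macrocyclic α-(tributylstannyl) dibenzyl ether, tris-TBS ether, (R) at Cα, drawn for a shift that inverts the lithium-bearing carbon | CC(C)(C)[Si](C)(C)Oc1cc2cc(c1O[Si](C)(C)C(C)(C)C)Oc1ccc(cc1)CCc1cccc(O[Si](C)(C)C(C)(C)C)c1Oc1cccc(c1)CO[C@@H]2[Sn](CCCC)(CCCC)CCCC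
A2 | alternative 1 | tris-TBS ether of the target with free (S)-carbinol | CC(C)(C)[Si](C)(C)Oc1cc2cc(c1O[Si](C)(C)C(C)(C)C)Oc1ccc(cc1)CCc1cccc(O[Si](C)(C)C(C)(C)C)c1Oc1cccc(c1)C[C@@H]2O
A3 | alternative 2 | seco bis-iodide (B4 and C1 iodides), tribenzyl ether, (S)-Cα TBS ether | Ic1ccc(cc1)Oc1cc(cc(OCc2ccccc2)c1OCc1ccccc1)[C@@H](O[Si](C)(C)C(C)(C)C)Cc1cccc(c1)Oc1c(I)cccc1OCc1ccccc1
A4 | alternative 2 | (E)-1,2-bis(tributylstannyl)ethene | CCCC[Sn](CCCC)(CCCC)/C=C/[Sn](CCCC)(CCCC)CCCC
A5 | alternative 2 | macrocyclic E-stilbene, tribenzyl ether and (S)-Cα TBS ether | c3ccccc3COc1cc2cc(c1OCc3ccccc3)Oc1ccc(cc1)/C=C/c1cccc(OCc3ccccc3)c1Oc1cccc(c1)C[C@@H]2O[Si](C)(C)C(C)(C)C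
A6 | alternative 3 | seco bis-phenol: ring A 3,5-dibromo-4-hydroxyphenyl, ring B 3,5-dichloro-4-hydroxyphenyl, C3 benzyl ether, (S)-Cα TBS ether | Oc1c(Br)cc(cc1Br)[C@@H](O[Si](C)(C)C(C)(C)C)Cc1cccc(c1)Oc1c(CCc2cc(Cl)c(O)c(Cl)c2)cccc1OCc1ccccc1
A7 | alternative 3 | macrocyclic diaryl ether with A3 bromide, A4 hydroxyl, ring B chlorides, C3 benzyl ether and (S)-Cα TBS ether | Brc1cc2cc(c1O)Oc1c(Cl)cc(cc1Cl)CCc1cccc(OCc3ccccc3)c1Oc1cccc(c1)C[C@@H]2O[Si](C)(C)C(C)(C)C
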